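The route rests on cutting the benzene ring at C3a–C4 and C7–C7a. Bromine addition to 2,5-dimethoxy-2,5-dihydrofuran (1, with bromine 2) gives the cyclic dibromo bis-acetal 3, a masked 2,3-dibromosuccinaldehyde whose four carbons map onto C4–C5(Br)–C6(Br)–C7; 1-methylpyrrole (4) supplies the pyrrole ring N1–C2–C3–C3a–C7a. One acid-mediated double Friedel–Crafts benzannulation of 4 with 3 should form both bonds, close the six-membered ring and aromatise it to 5,6-dibromo-1-methylindole (7), with both benzenoid bromines already placed. C3 formylation and C2 zincation–bromination then complete the achiral target 11.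

Key step: step 2

Remark: the target has no stereogenic element, so there is no enantiomer to secure; the sp3 stereocentres of 3, 5 and 6 are transient, are carried as mixtures and are erased on aromatisation.

Step 1
Reactants: 1 2,5-dimethoxy-2,5-dihydrofuran (commercial cis/trans mixture); 2 bromine
Product: 3 3,4-dibromo-2,5-dimethoxytetrahydrofuran (3,4-trans, racemic, mixture of acetal epimers)
Conditions: Br2 (1.0 equiv), solid NaHCO3, CH2Cl2, −20 → 0 °C, dark; aq Na2S2O3/NaHCO3 wash, used crude
Reagents that add atoms: bromine, BrBr
Why: Electrophilic anti addition of bromine to the isolated ring alkene through a bromonium ion should give the trans-dibromide, the bicarbonate buffer keeping adventitious HBr from cleaving the acetals; the new C–Br stereocentres are erased in step 2.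

Step 2
Reactants: 3 3,4-dibromo-2,5-dimethoxytetrahydrofuran (1.2 equiv); 4 1-methylpyrrole
Product: 7 5,6-dibromo-1-methylindole, via tetrahydrofuranylpyrrole 5 (not isolated), via 4-hydroxy-7-methoxytetrahydroindole 6 (not isolated)
Conditions: TfOH (0.2 equiv), ClCH2CH2Cl (0.05 M), 4 added over 2 h at 0 °C, then 60 °C
Reagents that add atoms: none
Why: Proposed new method: TfOH ionises one acetal of 3 to an α-bromo oxocarbenium ion that C2 of 4 captures to give 5; acid then cleaves the pyrrol-2-yl carbinyl C–O bond of 5 (methanol caps that carbon, the future C7), which unmasks the far acetal carbon as a protonated aldehyde that alkylates the adjacent C3 to give 6, so C7–C7a and C3a–C4 are both formed. The six-membered ring closes in an intramolecular Friedel–Crafts hydroxyalkylation, 6-exo-trig at the carbonyl carbon with the pyrrole C2=C3 bond inside the new ring. C7–OMe and C4–OH of 6 then ionise to pyrrole-stabilised (azafulvenium-type) cations that each shed the proton of the adjacent CHBr carbon, so methanol and water leave, both C–Br bonds stay and the ring becomes benzenoid; every sp3 stereocentre is erased, so none needs control. The closest known reaction type is the acid-mediated benzannulation of pyrroles to indoles and of indoles to carbazoles with 2,5-dimethoxytetrahydrofuran or 1,4-diketones; untested is the 3,4-dibromo bis-acetal, whose cations form less readily and whose bromines must survive the aromatisation. Regiochemistry is secured by the substrate: the four-carbon partner is symmetric, a four-carbon tether from C2 can reach only C3 (closure at the far α-carbon C5 would need a bridged, hopelessly strained ring), and first attack at C3 followed by closure at C2 would give the same indole. Proton loss in place of bromide loss is favoured by a Brønsted acid without halophilic metal, which ionises C–O but not C–Br bonds, and oligomerisation through intermolecular pyrrole alkylation is suppressed by adding 4 slowly to dilute excess 3.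

Step 3
Reactants: 7 5,6-dibromo-1-methylindole
Product: 9 5,6-dibromo-1-methylindole-3-carbaldehyde, via C3 iminium chloride 8 (not isolated)
Conditions: POCl3 (1.3 equiv), DMF, 0 → 40 °C; then 2 M aq NaOH, 0 °C → rt
Reagents that add atoms: N,N-dimethylformamide, CN(C)C=O (formyl carbon); water, O (aldehyde oxygen on hydrolysis)
Why: Vilsmeier–Haack formylation, in which the chloroiminium ion from DMF/POCl3 attacks C3, the most nucleophilic position of an N-alkylindole even with two ring bromines, and alkaline hydrolysis of iminium salt 8 should release the aldehyde while the aryl bromides stay inert.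

Step 4
Reactants: 9 5,6-dibromo-1-methylindole-3-carbaldehyde; 2 bromine
Product: 11 2,5,6-tribromo-1-methylindole-3-carbaldehyde, via indol-2-ylzinc chloride 10 (not isolated)
Conditions: TMPZnCl·LiCl (1.2 equiv), THF, 25 °C; then Br2 (1.2 equiv), −30 → 0 °C; aq Na2S2O3
Reagents that add atoms: bromine, BrBr
Why: Directed C–H zincation with a hindered TMP–zinc amide (Knochel-type base) should remove the most acidic proton, C2–H, flanked by N1 and the coordinating 3-formyl group, and the C–Zn bond tolerates the aldehyde and the aryl bromides before electrophilic bromodemetalation by Br2 places the C2 bromine.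

Compound list
1 | 2,5-dimethoxy-2,5-dihydrofuran (cis/trans mixture as purchased) | COC1C=CC(OC)O1 | starting material
2 | bromine | BrBr | starting material
3 | 3,4-dibromo-2,5-dimethoxytetrahydrofuran (3,4-trans, racemic, one enantiomer drawn, acetal carbons unassigned) | COC1OC(OC)[C@@H](Br)[C@@H]1Br | intermediate
4 | 1-methylpyrrole | Cn1cccc1 | starting material
5 | 2-(3,4-dibromo-5-methoxytetrahydrofuran-2-yl)-1-methylpyrrole (diastereomer mixture, not isolated) | COC1OC(c2cccn2C)C(Br)C1Br | intermediate
6 | 5,6-dibromo-7-methoxy-1-methyl-4,5,6,7-tetrahydroindol-4-ol (diastereomer mixture, not isolated) | Cn1ccc2C(O)C(Br)C(Br)C(OC)c12 | intermediate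
7 | 5,6-dibromo-1-methylindole | Cn1ccc2cc(Br)c(Br)cc21 | intermediate
8 | [(5,6-dibromo-1-methylindol-3-yl)methylidene]dimethyliminium chloride (not isolated) | C[N+](C)=Cc1cn(C)c2cc(Br)c(Br)cc12.[Cl-] | intermediate
9 | 5,6-dibromo-1-methylindole-3-carbaldehyde | Cn1cc(C=O)c2cc(Br)c(Br)cc21 | intermediate
10 | (5,6-dibromo-3-formyl-1-methylindol-2-yl)zinc chloride (LiCl complex, not isolated) | Cn1c([Zn]Cl)c(C=O)c2cc(Br)c(Br)cc21 | intermediate
11 | 2,5,6-tribromo-1-methylindole-3-carbaldehyde | Cn1c(Br)c(C=O)c2cc(Br)c(Br)cc21 | target

Total step count: 4
Longest linear sequence: 4 steps (1 → 3 → 7 → 9 → 11)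

Steps most likely to fail

Step 2. After the first alkylation, the pyrrolyl carbinyl cation may be captured by a second pyrrole (dipyrrolylmethane formation and oligomerisation) faster than the ring-closing alkylation at C3. During aromatisation an allylic C–Br bond may also ionise, so that a bromine is lost in place of a proton. The fallback uses known chemistry only, sets out from bromine 2 and comes back at 7. Purchased methyl 1H-indole-3-carboxylate F1 is dibrominated with bromine 2 in acetic acid at room temperature, where the 3-ester deactivates the pyrrole ring and steers both substitutions to C5 and C6, giving methyl 5,6-dibromo-1H-indole-3-carboxylate F2. Saponification (NaOH, aqueous MeOH, reflux; then HCl) gives 5,6-dibromo-1H-indole-3-carboxylic acid F3, which loses CO2 on heating to give 5,6-dibromo-1H-indole F4. N-Methylation (NaH, MeI, DMF, 0 °C) then delivers 7.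

Step 4. Zincation may be incomplete or may stray to C4–H or C7–H next to the ring bromines, or the amide base may add to the formyl group, so that bromine ends up on the wrong carbon or 9 is returned. The fallback sets out from 7 and comes back at 11, replacing steps 3 and 4. Compound 7 is oxidised with pyridinium tribromide (3 equiv, t-BuOH/H2O, rt) to 3,3,5,6-tetrabromo-1-methylindolin-2-one F5. Zinc dust in acetic acid removes the two C3 bromines, the aryl bromides being inert, to give 5,6-dibromo-1-methylindolin-2-one F6. Vilsmeier–Haack–Arnold bromoformylation (POBr3, DMF, CHCl3, reflux; aqueous NaHCO3) then formylates C3 and converts the lactam carbonyl into the C2 bromide in one operation, giving 11. The C2 bromine thus enters as bromide on an activated lactam instead of as Br+ on a carbanion.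

Step 1. Traces of HBr may ionise the acetal carbons of the cyclic product, so that methanol and HBr are lost toward bromofurans or the acetal centres scramble during bromination and isolation. The fallback sets out from bromine 2 and comes back at 7. Purchased (E)-1,1,4,4-tetramethoxybut-2-ene F7 (fumaraldehyde bis(dimethyl acetal)) adds bromine 2 (CH2Cl2, NaHCO3, 0 °C) to give meso-2,3-dibromo-1,1,4,4-tetramethoxybutane F8, an open-chain mask of the same dialdehyde with no ring oxygen to drive furan formation. F8 then takes the place of 3 in the annulation with 4 under the conditions of step 2, forming the same two C–C bonds with release of four methanol, and the route is rejoined at 7.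

Further compounds
F1 | step 2 | methyl 1H-indole-3-carboxylate (purchased) | COC(=O)c1c[nH]c2ccccc12
F2 | step 2 | methyl 5,6-dibromo-1H-indole-3-carboxylate | COC(=O)c1c[nH]c2cc(Br)c(Br)cc12
F3 | step 2 | 5,6-dibromo-1H-indole-3-carboxylic acid | OC(=O)c1c[nH]c2cc(Br)c(Br)cc12
F4 | step 2 | 5,6-dibromo-1H-indole | Brc1cc2cc[nH]c2cc1Br
F5 | step 4 | 3,3,5,6-tetrabromo-1-methylindolin-2-one | CN1C(=O)C(Br)(Br)c2cc(Br)c(Br)cc21
F6 | step 4 | 5,6-dibromo-1-methylindolin-2-one | CN1C(=O)Cc2cc(Br)c(Br)cc21
F7 | step 1 | (E)-1,1,4,4-tetramethoxybut-2-ene (purchased) | COC(OC)/C=C/C(OC)OC
F8 | step 1 | meso-2,3-dibromo-1,1,4,4-tetramethoxybutane | COC(OC)[C@H](Br)[C@H](Br)C(OC)OC
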